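**Retrosynthetic overview**
1. Salimabromide 21 ⇐ twofold aromatic bromination ⇐ enone 20 ⇐ allylic C–H oxidation ⇐ tetracyclic γ-lactone 18.
2. Enabling feature: in 18 the lactone oxygen sits on the cycloheptene CH next to the future ketone, and the lactone carbonyl on the CH shared by lactone, cycloheptene and tetralin. Both CH groups flank the benzylic CH, so the lactone is the oxygen-inserted form of a cyclobutanone fused across the styrene bond of a 1,2-dihydronaphthalene.
3. That cyclobutanone holds a temporary acyl–carbon bond, made to steer ring closure and cleaved again by O insertion. It comes from an intramolecular keteniminium–alkene cycloaddition of amide 14, whose (Z)-alkenyl tether on the quaternary carbon closes the seven-membered ring in the same event.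
4. 14 ⇐ (Z)-Wittig of α-quaternary aldehyde 9 ⇐ ester 7 ⇐ Suzuki ethylation, benzylic bromination/elimination, geminal dimethylation ⇐ β-keto ester 3 (asymmetric methylation sets the one stereocentre carried in) ⇐ 6-bromo-1-tetralone 1.
5. Ring order: the benzo-fused six-membered ring is bought and turned into the dihydronaphthalene; the key step then forms cycloheptene and cyclobutane and expands the latter to the γ-lactone.

Key step: step 10

Remark on the chemistry: the sense of induction in step 2 is assumed to be selectable through the catalyst antipode so that (R)-3 results; aqueous work-ups are implied.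

**Step 1**
Reactants: 1 6-bromo-3,4-dihydronaphthalen-1(2H)-one
Product: 2 methyl 6-bromo-1-oxo-1,2,3,4-tetrahydronaphthalene-2-carboxylate
Conditions: NaH, (MeO)2CO, THF, reflux; AcOH quench
Reagents that add atoms: dimethyl carbonate COC(=O)OC
Why: Claisen-type C-acylation of the ketone enolate, driven by deprotonation of the β-keto ester formed; the α-carbon is still configurationally labile.

**Step 2**
Reactants: 2 methyl 6-bromo-1-oxo-1,2,3,4-tetrahydronaphthalene-2-carboxylate
Product: 3 methyl (R)-6-bromo-2-methyl-1-oxo-1,2,3,4-tetrahydronaphthalene-2-carboxylate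
Conditions: MeI, Cs2CO3, chiral quaternary ammonium bromide (cinchona or N-spiro binaphthyl type, 5–10 mol %), toluene, −30 °C
Reagents that add atoms: iodomethane CI
Why: Asymmetric phase-transfer C-alkylation of a cyclic β-keto ester; the chiral ammonium ion pair should shield one enolate face and set the quaternary stereocentre, from which all later stereocentres are relayed.

**Step 3**
Reactants: 3 methyl (R)-6-bromo-2-methyl-1-oxo-1,2,3,4-tetrahydronaphthalene-2-carboxylate
Product: 4 methyl (R)-6-bromo-1,1,2-trimethyl-1,2,3,4-tetrahydronaphthalene-2-carboxylate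
Conditions: Me2Zn, TiCl4 (gives Me2TiCl2), CH2Cl2, −30 °C to rt
Reagents that add atoms: dimethylzinc C[Zn]C
Why: Titanium-mediated geminal dimethylation of an aryl ketone (methyl addition, ionisation to the tertiary benzylic cation, second methyl transfer); the quaternary neighbour has no hydrogen, so no ring alkene can form, and the stereocentre is not touched.

**Step 4**
Reactants: 4 methyl (R)-6-bromo-1,1,2-trimethyl-1,2,3,4-tetrahydronaphthalene-2-carboxylate
Product: 6 methyl (R)-6-bromo-1,1,2-trimethyl-1,2-dihydronaphthalene-2-carboxylate, via benzylic bromide 5 (not isolated)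
Conditions: NBS, AIBN (cat.), PhCF3, 85 °C; then DBU, 85 °C
Reagents that add atoms: none
Why: Wohl–Ziegler bromination at the only benzylic C–H position followed by E2 dehydrobromination should give the styrene-type alkene; the stereocentre is not involved.

**Step 5**
Reactants: 6 methyl (R)-6-bromo-1,1,2-trimethyl-1,2-dihydronaphthalene-2-carboxylate
Product: 7 methyl (R)-6-ethyl-1,1,2-trimethyl-1,2-dihydronaphthalene-2-carboxylate
Conditions: EtBF3K, Pd(dppf)Cl2 (5 mol %), Cs2CO3, THF/H2O, 80 °C
Reagents that add atoms: potassium ethyltrifluoroborate CC[B-](F)(F)F.[K+]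
Why: Suzuki–Miyaura sp2–sp3 coupling; the ethyl group is brought in only after the radical bromination so that it offers no competing benzylic C–H bonds.

**Step 6**
Reactants: 7 methyl (R)-6-ethyl-1,1,2-trimethyl-1,2-dihydronaphthalene-2-carboxylate
Product: 8 [(R)-6-ethyl-1,1,2-trimethyl-1,2-dihydronaphthalen-2-yl]methanol
Conditions: LiAlH4, THF, 0 °C to rt
Reagents that add atoms: none
Why: Hydride reduction of the hindered ester to the neopentyl alcohol; the styrene is inert to LiAlH4.

**Step 7**
Reactants: 8 [(R)-6-ethyl-1,1,2-trimethyl-1,2-dihydronaphthalen-2-yl]methanol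
Product: 9 (R)-6-ethyl-1,1,2-trimethyl-1,2-dihydronaphthalene-2-carbaldehyde
Conditions: Dess–Martin periodinane, NaHCO3, CH2Cl2, rt
Reagents that add atoms: none
Why: Dess–Martin oxidation to an α-quaternary aldehyde that cannot enolise, so the stereocentre is safe.

**Step 8**
Reactants: 10 (3-carboxypropyl)triphenylphosphonium bromide; 11 dimethylamine hydrochloride
Product: 12 [4-(dimethylamino)-4-oxobutyl]triphenylphosphonium bromide
Conditions: EDC·HCl, HOBt (cat.), i-Pr2NEt, CH2Cl2, rt
Reagents that add atoms: none
Why: Carbodiimide amide coupling gives the Wittig salt that already carries the tertiary amide needed for keteniminium formation.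

**Step 9**
Reactants: 9 (R)-6-ethyl-1,1,2-trimethyl-1,2-dihydronaphthalene-2-carbaldehyde; 12 [4-(dimethylamino)-4-oxobutyl]triphenylphosphonium bromide
Product: 14 (R,Z)-5-(6-ethyl-1,1,2-trimethyl-1,2-dihydronaphthalen-2-yl)-N,N-dimethylpent-4-enamide, via phosphorus ylide 13 (not isolated)
Conditions: KHMDS, THF, −78 °C to rt
Reagents that add atoms: none
Why: Salt-free Wittig olefination with a non-stabilised ylide should give the (Z)-alkene under kinetic control; the cis geometry is what lets the tether reach the ring alkene in step 10.

**Step 10**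
Reactants: 14 (R,Z)-5-(6-ethyl-1,1,2-trimethyl-1,2-dihydronaphthalen-2-yl)-N,N-dimethylpent-4-enamide
Product: 18 tetracyclic γ-lactone (didebromo-deoxo-salimabromide), via keteniminium triflate 15 (not isolated), via cyclobutaniminium triflate 16 (not isolated), via cyclobutanone 17 (not isolated)
Conditions: Tf2O, 2,4,6-collidine, ClCH2CH2Cl, −20 to 80 °C; then 30% H2O2, 2 M NaOH, THF, 0 °C; acidic work-up
Reagents that add atoms: hydrogen peroxide OO; water O
Why: Tf2O/collidine should convert the amide into keteniminium 15, whose central carbon attacks the styrene carbon next to the quaternary centre to give a benzylic cation that the enamine carbon captures (stepwise, formally [2+2]; closest known type: intramolecular keteniminium–alkene cycloaddition to cyclobutaniminium salts), and alkaline hydrogen peroxide then hydrolyses the iminium and effects Baeyer–Villiger oxygen insertion in the same flask. The cycloheptene closes as a seven-membered ring in the first C–C bond-forming event through the (Z)-alkenyl tether, the cyclobutane closes by collapse onto the benzylic cation, and the γ-lactone arises by 1,2-shift ring expansion (4 to 5) of the peroxide adduct. Both new bonds to the former styrene carbons form on the one alkene face the tether can reach, so the lactone α-carbon and the benzylic carbon are set cis to the tether by the quaternary stereocentre, the ketene-derived carbon is fixed by the cis ring fusion, and the C–O bond forms with retention at the migrating carbon. Regiochemistry of the cycloaddition is secured by the aryl group, which stabilises the cation only when the iminium carbon bonds to the non-benzylic alkene carbon. The step also needs oxygen insertion on the side of the ketene-derived carbon (the one bearing the CH2 group) and not on the side flanked by the quaternary carbon; this should be favoured because that carbon is the less encumbered secondary centre, and HOO− rather than a peracid leaves the cis-alkene untouched.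

**Step 11**
Reactants: 18 tetracyclic γ-lactone (didebromo-deoxo-salimabromide)
Product: 20 didebromosalimabromide (enone), via allylic tert-butyl peroxide 19 (not isolated)
Conditions: Rh2(cap)4 (1 mol %), t-BuOOH, K2CO3, CH2Cl2, rt
Reagents that add atoms: tert-butyl hydroperoxide CC(C)(C)OO
Why: Dirhodium-caprolactamate/TBHP allylic C–H oxidation; the only allylic CH2 should be oxidised through the mixed peroxide to the enone, and the other allylic carbon is quaternary so no transposition is possible.

**Step 12**
Reactants: 20 didebromosalimabromide (enone)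
Product: 21 salimabromide
Conditions: Br2 (2.2 equiv), AgOCOCF3, CF3CO2H, 0 °C to rt
Reagents that add atoms: bromine BrBr
Why: Electrophilic aromatic bromination with in situ trifluoroacetyl hypobromite; the two positions ortho to ethyl are activated by ortho/para alkyl groups while the third free position is shielded by the gem-dimethyl group, and the electron-poor enone alkene should not react.

**Compound list**
1 | 6-bromo-3,4-dihydronaphthalen-1(2H)-one | O=C1CCCc2cc(Br)ccc21 | starting material
2 | methyl 6-bromo-1-oxo-1,2,3,4-tetrahydronaphthalene-2-carboxylate (racemic) | COC(=O)C1CCc2cc(Br)ccc2C1=O | intermediate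
3 | methyl (R)-6-bromo-2-methyl-1-oxo-1,2,3,4-tetrahydronaphthalene-2-carboxylate | COC(=O)[C@]1(C)CCc2cc(Br)ccc2C1=O | intermediate
4 | methyl (R)-6-bromo-1,1,2-trimethyl-1,2,3,4-tetrahydronaphthalene-2-carboxylate | COC(=O)[C@]1(C)CCc2cc(Br)ccc2C1(C)C | intermediate
5 | methyl (2R)-4,6-dibromo-1,1,2-trimethyl-1,2,3,4-tetrahydronaphthalene-2-carboxylate (both C-4 epimers) | COC(=O)[C@]1(C)CC(Br)c2cc(Br)ccc2C1(C)C | intermediate (not isolated)
6 | methyl (R)-6-bromo-1,1,2-trimethyl-1,2-dihydronaphthalene-2-carboxylate | COC(=O)[C@]1(C)C=Cc2cc(Br)ccc2C1(C)C | intermediate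
7 | methyl (R)-6-ethyl-1,1,2-trimethyl-1,2-dihydronaphthalene-2-carboxylate | COC(=O)[C@]1(C)C=Cc2cc(CC)ccc2C1(C)C | intermediate
8 | [(R)-6-ethyl-1,1,2-trimethyl-1,2-dihydronaphthalen-2-yl]methanol | OC[C@]1(C)C=Cc2cc(CC)ccc2C1(C)C | intermediate
9 | (R)-6-ethyl-1,1,2-trimethyl-1,2-dihydronaphthalene-2-carbaldehyde | O=C[C@]1(C)C=Cc2cc(CC)ccc2C1(C)C | intermediate
10 | (3-carboxypropyl)triphenylphosphonium bromide | OC(=O)CCC[P+](c1ccccc1)(c1ccccc1)c1ccccc1.[Br-] | starting material
11 | dimethylamine hydrochloride | C[NH2+]C.[Cl-] | starting material
12 | [4-(dimethylamino)-4-oxobutyl]triphenylphosphonium bromide | CN(C)C(=O)CCC[P+](c1ccccc1)(c1ccccc1)c1ccccc1.[Br-] | intermediate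
13 | phosphorus ylide derived from 12 | CN(C)C(=O)CCC=P(c1ccccc1)(c1ccccc1)c1ccccc1 | intermediate (not isolated)
14 | (R,Z)-5-(6-ethyl-1,1,2-trimethyl-1,2-dihydronaphthalen-2-yl)-N,N-dimethylpent-4-enamide | CN(C)C(=O)CC/C=C\[C@]1(C)C=Cc2cc(CC)ccc2C1(C)C | intermediate
15 | keteniminium triflate of 14 (Me2N+=C=CH–CH2–(Z)-CH=CH– on the quaternary carbon) | C[N+](C)=C=CC/C=C\[C@]1(C)C=Cc2cc(CC)ccc2C1(C)C.[O-]S(=O)(=O)C(F)(F)F | intermediate (not isolated)
16 | cyclobutaniminium triflate: cyclobutane cis-fused on the former styrene bond, cycloheptene closed, all new bonds on the face of the tether | CCc1ccc2c(c1)[C@H]1[C@@H]3C(=[N+](C)C)[C@H]1[C@@](C)(C=CC3)C2(C)C.[O-]S(=O)(=O)C(F)(F)F | intermediate (not isolated)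
17 | cyclobutanone corresponding to 16 | CCc1ccc2c(c1)[C@H]1[C@@H]3C(=O)[C@H]1[C@@](C)(C=CC3)C2(C)C | intermediate (not isolated)
18 | tetracyclic γ-lactone: salimabromide lacking both bromine atoms and with CH2 in place of the ketone; configuration as in 21 | CCc1ccc2c(c1)[C@H]1[C@@H]3OC(=O)[C@H]1[C@@](C)(C=CC3)C2(C)C | intermediate
19 | allylic tert-butyl peroxide of 18 (OOt-Bu on the allylic CH next to the lactone O–CH; either epimer) | CCc1ccc2c(c1)[C@H]1[C@@H]3OC(=O)[C@H]1[C@@](C)(C=CC3OOC(C)(C)C)C2(C)C | intermediate (not isolated)
20 | didebromosalimabromide (enone) | CCc1ccc2c(c1)[C@H]1[C@@H]3OC(=O)[C@H]1[C@@](C)(C=CC3=O)C2(C)C | intermediate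
21 | salimabromide | CCc1c(Br)cc2c(c1Br)[C@H]1[C@@H]3OC(=O)[C@H]1[C@@](C)(C=CC3=O)C2(C)C | target

**Step count**
Total: 12 steps. Longest linear sequence: 11 steps (steps 1–7 and 9–12, from 1).

**Three steps most likely to fail**

1. Step 10. Oxygen insertion may occur with the wrong regiochemistry (migration of the ring carbon next to the quaternary centre), or the keteniminium may be lost by hydrolysis or oligomerisation before it reaches the hindered ring alkene. The fallback separates C–C and C–O bond formation and makes the C–O bond at a ketone α-carbon, where regiochemistry is unambiguous. It sets out from 14: the cycloaddition is run as before but quenched only with aqueous NaHCO3 (60 °C), and cyclobutanone 17 is isolated. Allylic oxidation (Rh2(cap)4, t-BuOOH) should give the cyclobutanone-enone β-diketone F1. Aqueous LiOH in THF should open the strained four-membered ketone by retro-Claisen cleavage of the bond to the doubly activated carbon, giving the cycloheptenone carboxylic acid F2 with the cis configuration from the cycloaddition retained. [Hydroxy(tosyloxy)iodo]benzene in MeCN should then effect α-oxylactonisation of this 5-oxo acid, and the route is rejoined at 20.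

2. Step 3. The second methyl transfer may stall at the very hindered benzylic position next to the quaternary carbon (carbinol, chloride or exocyclic alkene instead of the gem-dimethyl group). The fallback sets out from 3 and separates the two C–C bond formations: MeMgCl/CeCl3 (THF, −78 °C) should add to the ketone only and give the tertiary benzylic carbinol F3, which can be isolated. AlMe3 with catalytic TMSOTf (CH2Cl2, 0 °C to rt) should then ionise and methylate it (SN1 methylation of a tertiary benzylic alcohol), returning to the route at 4.

3. Step 2. Facial discrimination in the ion pair may be poor with the small electrophile MeI, giving low enantiomeric purity. The fallback sets the stereocentre by Pd-catalysed decarboxylative asymmetric allylic alkylation instead and sets out from 1. NaH/diallyl carbonate should give the allyl β-keto ester F4, and MeI/K2CO3 the racemic methylated allyl ester F5. Pd2(dba)3 with (S)-t-Bu-PHOX (THF, 25 °C) should give the (S)-allyl ketone F6. Isomerisation with RuHCl(CO)(PPh3)3 should give the (E)-propenyl ketone F7, and ozonolysis (O3, then Me2S) the keto aldehyde F8. Pinnick oxidation to the β-keto acid F9 and immediate esterification with TMSCHN2 at 0 °C should return to the route at 3.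

**Further compounds**
F1 | step 10 | cyclobutanone-enone (17 with C=O at the allylic CH2; β-diketone) | CCc1ccc2c(c1)[C@H]1[C@@H]3C(=O)[C@H]1[C@@](C)(C=CC3=O)C2(C)C
F2 | step 10 | cycloheptenone carboxylic acid (20 without the lactone C–O bond: CO2H on the ring-fusion CH, CH2 next to the ketone) | CCc1ccc2c(c1)[C@H]1CC(=O)C=C[C@@](C)(C2(C)C)[C@@H]1C(=O)O
F3 | step 3 | methyl (2R)-6-bromo-1-hydroxy-1,2-dimethyl-1,2,3,4-tetrahydronaphthalene-2-carboxylate (either C-1 epimer) | COC(=O)[C@]1(C)CCc2cc(Br)ccc2C1(C)O
F4 | step 2 | allyl 6-bromo-1-oxo-1,2,3,4-tetrahydronaphthalene-2-carboxylate | C=CCOC(=O)C1CCc2cc(Br)ccc2C1=O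
F5 | step 2 | allyl 6-bromo-2-methyl-1-oxo-1,2,3,4-tetrahydronaphthalene-2-carboxylate (racemic) | C=CCOC(=O)C1(C)CCc2cc(Br)ccc2C1=O
F6 | step 2 | (S)-2-allyl-6-bromo-2-methyl-3,4-dihydronaphthalen-1(2H)-one | C=CC[C@]1(C)CCc2cc(Br)ccc2C1=O
F7 | step 2 | (S)-6-bromo-2-methyl-2-[(E)-prop-1-enyl]-3,4-dihydronaphthalen-1(2H)-one | C/C=C/[C@]1(C)CCc2cc(Br)ccc2C1=O
F8 | step 2 | (S)-6-bromo-2-methyl-1-oxo-1,2,3,4-tetrahydronaphthalene-2-carbaldehyde | O=C[C@]1(C)CCc2cc(Br)ccc2C1=O
F9 | step 2 | (R)-6-bromo-2-methyl-1-oxo-1,2,3,4-tetrahydronaphthalene-2-carboxylic acid | OC(=O)[C@]1(C)CCc2cc(Br)ccc2C1=O
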